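**Retrosynthetic overview**

1. Numbering and feature: C8 is the acetoxy-bearing bridgehead, flanked by C7 (ArCH) and C9 (OCH2); C8' is the CH bridgehead, flanked by C7' (ArCH) and C9' (OCH2); ring A = C7'–O–C9–C8–C8', ring B = C7–O–C9'–C8'–C8. The plan rests on ring A: aryl on C7', C9' on C8' and oxygen on C8 sit on alternating faces, which is what a carbon nucleophile at C8' followed by an oxygen electrophile at C8 of a C7'-aryl butenolide (C8=C8', C9 as lactone carbonyl) should give if each enters trans to its neighbour.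
2. Late stage: the phenol benzyl ethers and the C8 acetate come last; C9 is reduced from lactone carbonyl to CH2 after ring B has been closed by attack of the C7 oxygen on a C9' mesylate, the C9' oxygen arising by Tamao oxidation of a silylmethyl group.
3. Key disconnection: C8'–C9' and C8–O across the butenolide double bond, with the silyl-protected C7 arm already on C8 so that it ends cis to C9'.
4. Butenolide: C9 comes from CO by carbonylative lactonisation of a (Z)-iodoalkenol, itself made by hydroxyl-directed trans-hydroalumination of a mono-silylated 1,4-diarylbut-2-yne-1,4-diol. C7 is set by lipase resolution of an ethynyl carbinol and C7' by BINOL-controlled alkynylzinc addition, both from O-benzylvanillin. Benzyl ethers protect the phenols because they must survive fluoride and peroxide.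
5. Ring order: ring A first (as the butenolide, step 6), then ring B (step 11); ring A is kept and only reduced at C9 (steps 12 and 13).

Key step: step 8

Abbreviation: Ar = 4-(benzyloxy)-3-methoxyphenyl.

Assumption: the (S)-BINOL/Ti(OiPr)4 alkynylzinc addition of step 4 is taken to attack the Si face of aldehyde 1, as it does with simple aryl aldehydes; should alkyne 5 reverse this preference, (R)-BINOL would be used and nothing else would change.

**Route**

Step 1
Reactants: 1 4-(benzyloxy)-3-methoxybenzaldehyde; 2 ethynylmagnesium bromide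
Product: 3 rac-1-Ar-prop-2-yn-1-ol
Conditions: THF, 0 °C; H2O
Reagents that add atoms: none
Why: Grignard 1,2-addition of the acetylide to the aldehyde should give the racemic propargylic alcohol, whose single stereocentre (the later C7) is resolved in step 2.

Step 2
Reactants: 3 rac-1-Ar-prop-2-yn-1-ol
Product: 4 (S)-1-Ar-prop-2-yn-1-ol
Conditions: immobilised Candida antarctica lipase B, vinyl acetate, tBuOMe, 30 °C, to ca. 55% conversion; chromatography
Reagents that add atoms: none
Why: Lipase-catalysed kinetic resolution by transesterification should acetylate the (R)-alcohol (aryl in the large pocket, ethynyl in the small one) and leave (S)-4 in high enantiomeric purity once conversion passes one half.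

Step 3
Reactants: 4 (S)-1-Ar-prop-2-yn-1-ol
Product: 5 (S)-1-Ar-1-(triethylsilyloxy)prop-2-yne
Conditions: Et3SiCl, imidazole, CH2Cl2, 0 °C
Reagents that add atoms: chlorotriethylsilane CC[Si](Cl)(CC)CC
Why: O-silylation leaves the stereocentre untouched and installs the ether that stays on the C7 oxygen until ring B is closed.

Step 4
Reactants: 5 (S)-1-Ar-1-(triethylsilyloxy)prop-2-yne; 1 4-(benzyloxy)-3-methoxybenzaldehyde
Product: 6 (1R,4R)-1,4-bis(Ar)-4-(triethylsilyloxy)but-2-yn-1-ol
Conditions: 5 (2 equiv), Et2Zn (2 equiv), Cy2NH (5 mol %), Et2O, rt; (S)-BINOL (20 mol %), Ti(OiPr)4 (50 mol %); 1 (1 equiv), rt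
Reagents that add atoms: none
Why: Catalytic asymmetric alkynylzinc addition to an aryl aldehyde under BINOL–titanium control should deliver the alkynyl group to the Si face of 1 and set C7' as (R), the remote C7 centre having no influence, and any C7' epimer is a diastereomer removable by chromatography.

Step 5
Reactants: 6 (1R,4R)-1,4-bis(Ar)-4-(triethylsilyloxy)but-2-yn-1-ol
Product: 8 (1S,2Z,4R)-1,4-bis(Ar)-3-iodo-4-(triethylsilyloxy)but-2-en-1-ol, via cyclic alkenylaluminate 7 (not isolated)
Conditions: NaAlH2(OCH2CH2OMe)2, THF, −20 → 0 °C; EtOAc; N-iodosuccinimide, −78 °C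
Reagents that add atoms: N-iodosuccinimide O=C1CCC(=O)N1I
Why: Hydroxyl-directed trans-hydroalumination: the C7' alkoxide binds the aluminium hydride, hydride goes to C8' and aluminium to C8 within a five-membered oxaaluminacycle, and iodine replaces aluminium with retention, so the C8 iodide ends cis to the C7' carbinol.

Step 6
Reactants: 8 (1S,2Z,4R)-1,4-bis(Ar)-3-iodo-4-(triethylsilyloxy)but-2-en-1-ol; 9 carbon monoxide
Product: 10 (5S)-5-Ar-3-[(R)-Ar(triethylsilyloxy)methyl]furan-2(5H)-one
Conditions: CO (1 atm), PdCl2(PPh3)2 (5 mol %), K2CO3 (suspension), THF, 40 °C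
Reagents that add atoms: none
Why: Palladium-catalysed carbonylative lactonisation: zerovalent palladium inserts into the C8–I bond, CO inserts, and the cis C7' hydroxyl captures the acylpalladium to close ring A as the butenolide; no bond at C7 or C7' is broken, which is why this is preferred to cyclocarbonylations that pass through allenylpalladium species.

Step 7
Reactants: 11 (chloromethyl)(isopropoxy)dimethylsilane
Product: 12 [(isopropoxydimethylsilyl)methyl]magnesium chloride
Conditions: Mg, BrCH2CH2Br (cat.), THF, reflux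
Reagents that add atoms: magnesium [Mg]
Why: Insertion of magnesium into the C–Cl bond gives the α-silyl Grignard reagent that serves as a hydroxymethyl anion equivalent.

Step 8
Reactants: 10 (5S)-5-Ar-3-[(R)-Ar(triethylsilyloxy)methyl]furan-2(5H)-one; 12 [(isopropoxydimethylsilyl)methyl]magnesium chloride
Product: 15 (3R,4R,5S)-5-Ar-3-[(R)-Ar(triethylsilyloxy)methyl]-4-{[isopropoxy(dimethyl)silyl]methyl}-3-(trimethylsilyloxy)dihydrofuran-2(3H)-one, via silyl ketene acetal 13 (not isolated), via silyloxy epoxide 14 (not isolated)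
Conditions: 12 (2.5 equiv, slow addition), CuBr·SMe2 (20 mol %), Me3SiCl (4 equiv), HMPA (2 equiv), THF, −78 → −40 °C; pentane, filtration, evaporation; dimethyldioxirane (acetone), CH2Cl2, −78 °C
Reagents that add atoms: chlorotrimethylsilane C[Si](C)(C)Cl; dimethyldioxirane CC1(C)OO1
Why: The Grignard reagent transmetalates to monovalent copper and the organocopper species adds to C8' of the enoate (π-complex, β-cuprio trivalent-copper enolate, reductive elimination) while Me3SiCl captures the enolate oxygen, so the C8'–C9' bond forms and ketene acetal 13 is released; dimethyldioxirane then transfers oxygen to the C8=C9 bond of 13 to give epoxide 14, which opens with a 1,4 shift of the Me3Si group to the new oxygen and leaves the C8–O bond of 15. The closest known reaction types are the chlorosilane-accelerated copper-catalysed conjugate addition of Grignard reagents to γ-substituted butenolides and the Rubottom oxidation of silyl ketene acetals. No ring is closed, ring A being in place since step 6. C8' is controlled by the C7' aryl group, which shields one face of the nearly flat butenolide so that the copper reagent enters anti to it and C9' ends trans to the aryl group. C8 is controlled by the new C9' arm on the adjacent carbon, which sends the oxidant to the opposite face of 13, so that oxygen ends cis to the C7' aryl group and the C7 arm cis to C9', as ring B requires. The step needs 1,4-addition in preference to attack at the lactone carbonyl or removal of the acidic C7' hydrogen, and it needs the C7 silyl ether to stay in place; the soft copper reagent at low temperature is meant to secure the first, and silyl trapping, which never leaves a free enolate β to the C7 silyloxy group, the second.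

Step 9
Reactants: 15 (3R,4R,5S)-5-Ar-3-[(R)-Ar(triethylsilyloxy)methyl]-4-{[isopropoxy(dimethyl)silyl]methyl}-3-(trimethylsilyloxy)dihydrofuran-2(3H)-one
Product: 16 (3R,4R,5S)-5-Ar-3-[(R)-Ar(triethylsilyloxy)methyl]-3-hydroxy-4-(hydroxymethyl)dihydrofuran-2(3H)-one
Conditions: KF, KHCO3, 30% H2O2, THF/MeOH, 0 °C → rt
Reagents that add atoms: hydrogen peroxide OO
Why: Tamao oxidation: hydroperoxide adds to the fluoride-activated alkoxysilane and C9' migrates from silicon to oxygen, so C–Si becomes C9'–OH without touching a stereocentre, while KF in methanol also removes the labile tertiary Me3Si ether and should leave the Et3Si and benzyl ethers in place.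

Step 10
Reactants: 16 (3R,4R,5S)-5-Ar-3-[(R)-Ar(triethylsilyloxy)methyl]-3-hydroxy-4-(hydroxymethyl)dihydrofuran-2(3H)-one
Product: 17 primary (C9') methanesulfonate of 16
Conditions: MeSO2Cl, Et3N, CH2Cl2, −20 °C
Reagents that add atoms: methanesulfonyl chloride CS(=O)(=O)Cl
Why: Sulfonylation of the primary C9' hydroxyl is far faster than that of the tertiary C8 hydroxyl, so only C9' becomes a leaving group.

Step 11
Reactants: 17 primary (C9') methanesulfonate of 16
Product: 19 (3S,3aR,6R,6aR)-3,6-bis(Ar)-6a-hydroxytetrahydro-1H,3H-furo[3,4-c]furan-1-one, via hydroxy mesylate 18 (not isolated)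
Conditions: HF·pyridine, pyridine, THF, 0 °C → rt; 2,6-lutidine, 50 °C
Reagents that add atoms: none
Why: Fluoride cleaves the Et3Si ether and the freed C7 hydroxyl displaces the primary mesylate (Williamson etherification, 5-exo-tet) to close ring B; C7 keeps its configuration because it is not the electrophilic carbon, the cis fusion follows from the cis C7 arm and C9' on ring A, and the absence of strong base is meant to suppress retro-aldol cleavage of the C7–C8 bond.

Step 12
Reactants: 19 (3S,3aR,6R,6aR)-3,6-bis(Ar)-6a-hydroxytetrahydro-1H,3H-furo[3,4-c]furan-1-one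
Product: 20 (3S,3aR,6R,6aR)-3,6-bis(Ar)tetrahydro-1H,3H-furo[3,4-c]furan-1,6a-diol (lactol; C1 epimers)
Conditions: iBu2AlH (2.5 equiv), CH2Cl2, −78 °C; aq. potassium sodium tartrate
Reagents that add atoms: none
Why: Hydride addition to the lactone carbonyl at low temperature stops at the aluminium hemiacetal, which gives the lactol on work-up, one equivalent of hydride being consumed by the C8 hydroxyl; the new C9 centre is of no consequence.

Step 13
Reactants: 20 (3S,3aR,6R,6aR)-3,6-bis(Ar)tetrahydro-1H,3H-furo[3,4-c]furan-1,6a-diol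
Product: 21 (3R,3aS,6S,6aR)-3,6-bis(Ar)-3,4,6,6a-tetrahydro-1H-furo[3,4-c]furan-3a-ol
Conditions: Et3SiH, BF3·OEt2, CH2Cl2, −78 → −40 °C
Reagents that add atoms: none
Why: Ionic hydrogenation of the lactol: BF3 ionises the anomeric hydroxyl to a ring A oxocarbenium ion that Et3SiH reduces to the C9 methylene, the low temperature being chosen so that the benzylic C7–O and C7'–O bonds are not ionised.

Step 14
Reactants: 21 (3R,3aS,6S,6aR)-3,6-bis(Ar)-3,4,6,6a-tetrahydro-1H-furo[3,4-c]furan-3a-ol
Product: 22 (3R,3aS,6S,6aR)-3,6-bis(Ar)-3,4,6,6a-tetrahydro-1H-furo[3,4-c]furan-3a-yl acetate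
Conditions: Ac2O, Et3N, 4-(dimethylamino)pyridine (1 equiv), CH2Cl2, 40 °C
Reagents that add atoms: acetic anhydride CC(=O)OC(C)=O
Why: Nucleophilic catalysis through the N-acetylpyridinium salt should acetylate the hindered tertiary C8 hydroxyl, the only free hydroxyl in 21.

Step 15
Reactants: 22 (3R,3aS,6S,6aR)-3,6-bis(Ar)-3,4,6,6a-tetrahydro-1H-furo[3,4-c]furan-3a-yl acetate
Product: 23 1-acetoxypinoresinol
Conditions: H2 (1 atm), 10% Pd/C, EtOAc, rt, stopped at consumption of 22
Reagents that add atoms: none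
Why: Hydrogenolysis of the two aryl benzyl ethers over palladium is much faster than cleavage of the benzylic C–O bonds of the bicyclic ether, so both phenols should be freed while the acetate and all four stereocentres stay untouched.

**Compound list**

1 | 4-(benzyloxy)-3-methoxybenzaldehyde (O-benzylvanillin, ArCHO) | COc1cc(C=O)ccc1OCc1ccccc1 | starting material
2 | ethynylmagnesium bromide | C#C[Mg]Br | starting material
3 | rac-1-Ar-prop-2-yn-1-ol | COc1cc(C(O)C#C)ccc1OCc1ccccc1 | intermediate
4 | (S)-1-Ar-prop-2-yn-1-ol | COc1cc([C@@H](O)C#C)ccc1OCc1ccccc1 | intermediate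
5 | (S)-1-Ar-1-(triethylsilyloxy)prop-2-yne | COc1cc([C@@H](O[Si](CC)(CC)CC)C#C)ccc1OCc1ccccc1 | intermediate
6 | (1R,4R)-1,4-bis(Ar)-4-(triethylsilyloxy)but-2-yn-1-ol (C1 = C7', C4 = C7) | COc1cc([C@@H](O)C#C[C@H](O[Si](CC)(CC)CC)c2ccc(OCc3ccccc3)c(OC)c2)ccc1OCc1ccccc1 | intermediate
7 | sodium cyclic alkenylaluminate: 2,2-bis(2-methoxyethoxy)-1,2-oxaaluminol-2-uide ring O–Al–C8=C8'–C7', with (S)-C7' bearing Ar and C8 bearing the (R)-Ar(triethylsilyloxy)methyl group | [Na+].COCCO[Al-]1(OCCOC)O[C@H](c2ccc(OCc3ccccc3)c(OC)c2)C=C1[C@H](O[Si](CC)(CC)CC)c1ccc(OCc2ccccc2)c(OC)c1 | intermediate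
8 | (1S,2Z,4R)-1,4-bis(Ar)-3-iodo-4-(triethylsilyloxy)but-2-en-1-ol | COc1cc([C@@H](O)/C=C(\I)[C@H](O[Si](CC)(CC)CC)c2ccc(OCc3ccccc3)c(OC)c2)ccc1OCc1ccccc1 | intermediate
9 | carbon monoxide | [C-]#[O+] | starting material
10 | (5S)-5-Ar-3-[(R)-Ar(triethylsilyloxy)methyl]furan-2(5H)-one | COc1cc([C@H]2OC(=O)C([C@H](O[Si](CC)(CC)CC)c3ccc(OCc4ccccc4)c(OC)c3)=C2)ccc1OCc1ccccc1 | intermediate
11 | (chloromethyl)(isopropoxy)dimethylsilane | CC(C)O[Si](C)(C)CCl | starting material
12 | [(isopropoxydimethylsilyl)methyl]magnesium chloride | CC(C)O[Si](C)(C)C[Mg]Cl | intermediate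
13 | silyl ketene acetal: (4S,5S)-5-Ar-3-[(R)-Ar(triethylsilyloxy)methyl]-4-{[isopropoxy(dimethyl)silyl]methyl}-2-(trimethylsilyloxy)-4,5-dihydrofuran (Ar and silylmethyl trans) | COc1cc([C@H]2OC(O[Si](C)(C)C)=C([C@H](O[Si](CC)(CC)CC)c3ccc(OCc4ccccc4)c(OC)c3)[C@@H]2C[Si](C)(C)OC(C)C)ccc1OCc1ccccc1 | intermediate
14 | silyloxy epoxide: 13 with an oxirane across C8–C9, its oxygen on the face of the C7' aryl group and opposite to the C9' arm | COc1cc([C@H]2O[C@@]3(O[Si](C)(C)C)O[C@@]3([C@H](O[Si](CC)(CC)CC)c4ccc(OCc5ccccc5)c(OC)c4)[C@@H]2C[Si](C)(C)OC(C)C)ccc1OCc1ccccc1 | intermediate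
15 | (3R,4R,5S)-5-Ar-3-[(R)-Ar(triethylsilyloxy)methyl]-4-{[isopropoxy(dimethyl)silyl]methyl}-3-(trimethylsilyloxy)dihydrofuran-2(3H)-one | COc1cc([C@H]2OC(=O)[C@](O[Si](C)(C)C)([C@H](O[Si](CC)(CC)CC)c3ccc(OCc4ccccc4)c(OC)c3)[C@@H]2C[Si](C)(C)OC(C)C)ccc1OCc1ccccc1 | intermediate
16 | (3R,4R,5S)-5-Ar-3-[(R)-Ar(triethylsilyloxy)methyl]-3-hydroxy-4-(hydroxymethyl)dihydrofuran-2(3H)-one | COc1cc([C@H]2OC(=O)[C@](O)([C@H](O[Si](CC)(CC)CC)c3ccc(OCc4ccccc4)c(OC)c3)[C@@H]2CO)ccc1OCc1ccccc1 | intermediate
17 | primary (C9') methanesulfonate of 16 | COc1cc([C@H]2OC(=O)[C@](O)([C@H](O[Si](CC)(CC)CC)c3ccc(OCc4ccccc4)c(OC)c3)[C@@H]2COS(C)(=O)=O)ccc1OCc1ccccc1 | intermediate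
18 | hydroxy mesylate: 17 without the triethylsilyl group (free (R)-C7 hydroxyl) | COc1cc([C@H]2OC(=O)[C@](O)([C@H](O)c3ccc(OCc4ccccc4)c(OC)c3)[C@@H]2COS(C)(=O)=O)ccc1OCc1ccccc1 | intermediate
19 | (3S,3aR,6R,6aR)-3,6-bis(Ar)-6a-hydroxytetrahydro-1H,3H-furo[3,4-c]furan-1-one (C1 = C9, C3 = C7', C3a = C8', C4 = C9', C6 = C7, C6a = C8) | COc1cc([C@H]2OC(=O)[C@]3(O)[C@@H](c4ccc(OCc5ccccc5)c(OC)c4)OC[C@H]23)ccc1OCc1ccccc1 | intermediate
20 | lactol of 19: (3S,3aR,6R,6aR)-3,6-bis(Ar)tetrahydro-1H,3H-furo[3,4-c]furan-1,6a-diol, C1 epimers | COc1cc([C@H]2OC(O)[C@]3(O)[C@@H](c4ccc(OCc5ccccc5)c(OC)c4)OC[C@H]23)ccc1OCc1ccccc1 | intermediate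
21 | (3R,3aS,6S,6aR)-3,6-bis(Ar)-3,4,6,6a-tetrahydro-1H-furo[3,4-c]furan-3a-ol (1-hydroxypinoresinol dibenzyl ether; C3 = C7, C3a = C8, C6 = C7', C6a = C8') | COc1cc([C@H]2OC[C@]3(O)[C@@H](c4ccc(OCc5ccccc5)c(OC)c4)OC[C@H]23)ccc1OCc1ccccc1 | intermediate
22 | (3R,3aS,6S,6aR)-3,6-bis(Ar)-3,4,6,6a-tetrahydro-1H-furo[3,4-c]furan-3a-yl acetate | COc1cc([C@H]2OC[C@]3(OC(C)=O)[C@@H](c4ccc(OCc5ccccc5)c(OC)c4)OC[C@H]23)ccc1OCc1ccccc1 | intermediate
23 | 1-acetoxypinoresinol, (3R,3aS,6S,6aR)-3,6-bis(4-hydroxy-3-methoxyphenyl)-3,4,6,6a-tetrahydro-1H-furo[3,4-c]furan-3a-yl acetate | COc1cc([C@H]2OC[C@]3(OC(C)=O)[C@@H](c4ccc(O)c(OC)c4)OC[C@H]23)ccc1O | target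

**Step count**

Total: 15 steps. Longest linear sequence: 14 steps (steps 1–6 and 8–15, from 1); step 7 is a one-step side branch to 12.

**Steps most likely to fail**

Step 8. The basic Grignard system may remove the acidic C7' hydrogen of the butenolide and erode its configuration, the labile ketene acetal may be lost before oxidation, or oxygen may be transferred to both of its faces. The fallback sets out from 10 and comes back at 16, and separates the two events. Compound 10 is treated with the less basic stoichiometric organocopper reagent from 12 and CuBr·SMe2 (1:1) and Me3SiCl at −78 °C and quenched with aq. NH4Cl, to give the trans-4,5-disubstituted lactone F1 as a mixture at C8. KN(SiMe3)2 in THF at −78 °C then gives the potassium enolate F2, which at this temperature should not expel the C7 silyloxy group. 2-(Phenylsulfonyl)-3-phenyloxaziridine hydroxylates F2 on the face away from the C9' arm to give the α-hydroxy lactone F3, and the conditions of step 9 convert F3 into 16.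

Step 5. The alkenylaluminate carries the C7 silyloxy group β to aluminium and may eliminate it to an allene, or the silyl ether may be lost. The fallback sets out from 6 and comes back at 8. Trans-hydrosilylation catalysed by [Cp*Ru(MeCN)3]PF6 with BnMe2SiH (CH2Cl2, 0 °C) should place silicon on C8, distal to the free hydroxyl, and give the (Z)-alkenylsilane F4. N-Iodosuccinimide with 2,6-lutidine in MeCN then exchanges silicon for iodine with retention to give 8.

Step 13. Ionisation of the α-hydroxy lactol may be slow enough that the Lewis acid also ionises the benzylic C7–O or C7'–O bonds, with epimerisation or reductive ring opening. The fallback sets out from 19 and comes back at 21, bypassing steps 12 and 13. LiAlH4 in THF at 0 °C opens the lactone to the triol F5. MeSO2Cl in pyridine at 0 °C sulfonylates the primary C9 hydroxyl to the mesylate F6, which is displaced in the same flask by the C7' hydroxyl (5-exo-tet) to rebuild ring A as the ether 21, with retention at C7' and no Lewis acid present.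

**Further compounds**

F1 | step 8 | (4S,5S)-5-Ar-3-[(S)-Ar(triethylsilyloxy)methyl]-4-{[isopropoxy(dimethyl)silyl]methyl}dihydrofuran-2(3H)-one, C3 (C8) epimers | COc1cc([C@H]2OC(=O)C([C@H](O[Si](CC)(CC)CC)c3ccc(OCc4ccccc4)c(OC)c3)[C@@H]2C[Si](C)(C)OC(C)C)ccc1OCc1ccccc1
F2 | step 8 | potassium enolate of F1 | [K+].COc1cc([C@H]2OC([O-])=C([C@H](O[Si](CC)(CC)CC)c3ccc(OCc4ccccc4)c(OC)c3)[C@@H]2C[Si](C)(C)OC(C)C)ccc1OCc1ccccc1
F3 | step 8 | (3R,4R,5S)-5-Ar-3-[(R)-Ar(triethylsilyloxy)methyl]-3-hydroxy-4-{[isopropoxy(dimethyl)silyl]methyl}dihydrofuran-2(3H)-one | COc1cc([C@H]2OC(=O)[C@](O)([C@H](O[Si](CC)(CC)CC)c3ccc(OCc4ccccc4)c(OC)c3)[C@@H]2C[Si](C)(C)OC(C)C)ccc1OCc1ccccc1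
F4 | step 5 | (1S,2Z,4R)-1,4-bis(Ar)-3-[benzyl(dimethyl)silyl]-4-(triethylsilyloxy)but-2-en-1-ol | COc1cc([C@@H](O)/C=C(\[Si](C)(C)Cc2ccccc2)[C@H](O[Si](CC)(CC)CC)c2ccc(OCc3ccccc3)c(OC)c2)ccc1OCc1ccccc1
F5 | step 13 | triol: ring B tetrahydrofuran with 2-Ar (C7), 3-hydroxy-3-(hydroxymethyl) (C8, C9) and 4-[(S)-Ar(hydroxy)methyl] (C8', C7') | COc1cc([C@@H](O)[C@H]2CO[C@H](c3ccc(OCc4ccccc4)c(OC)c3)[C@@]2(O)CO)ccc1OCc1ccccc1
F6 | step 13 | primary (C9) methanesulfonate of F5 | COc1cc([C@@H](O)[C@H]2CO[C@H](c3ccc(OCc4ccccc4)c(OC)c3)[C@@]2(O)COS(C)(=O)=O)ccc1OCc1ccccc1
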